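**Retrosynthetic overview**
1. Target ⇒ hydrogenolysis of two benzyl esters; the malate ester C–O bond ⇒ primary alcohol of the lactone core + (R)-O-trifluoroacetylmalic anhydride, opened at C1.
2. Lactone C–O bond, quaternary C2 and the adjacent CH ⇒ one catalytic enantioselective 5-exo oxa-Michael lactonisation/protonation of an achiral tetrasubstituted butenedioate carrying a CH2CH2CO2H arm.
3. Tetrasubstituted alkene ⇒ Horner–Wadsworth–Emmons reaction of an alkylated benzyl phosphonoacetate with 1-benzyl 2-oxoglutarate.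
4. Building blocks ⇒ benzyl diethylphosphonoacetate + 10-bromodecan-1-ol; 2-oxoglutaric acid + BnBr; (R)-malic acid + TFAA.
5. Ring order: the γ-lactone is the only ring of the target and is closed in step 4; the anhydride ring of the malate reagent is made in step 5 and opened again in step 6.

Assumptions: the target is read as (3R)-4-{[(11S)-11-carboxy-11-[(2R)-2-carboxy-5-oxooxolan-2-yl]undecyl]oxy}-3-hydroxy-4-oxobutanoic acid, i.e. (R)-malate; the step 4 catalyst SQ is the commercial quinidine- or quinine-derived 9-epi squaramide 3-{[3,5-bis(trifluoromethyl)phenyl]amino}-4-[(6′-methoxycinchonan-9-yl)amino]cyclobut-3-ene-1,2-dione, whose sense of induction is to be established on the first run.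

**Step 1**
Reactants: 1 benzyl diethylphosphonoacetate; 2 10-bromodecan-1-ol
Product: 3 benzyl (±)-2-(diethoxyphosphoryl)-12-hydroxydodecanoate
Conditions: 1 (1.5 equiv), NaH (1.4 equiv), THF/DMF 1:1, 0 °C; then 2 (1.0 equiv), 60 °C, 16 h
Reagents that add atoms: none
Why: Malonate-type SN2 C-alkylation of the sodium phosphonoacetate carbanion by the primary bromide; the carbanion (pKa about 19) is too weak a base to ionise the alcohol, so no protection is needed, excess 1 limits dialkylation, and the new stereocentre is racemic and is erased in step 3.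

**Step 2**
Reactants: 4 2-oxoglutaric acid
Product: 5 5-(benzyloxy)-4,5-dioxopentanoic acid (1-benzyl 2-oxoglutarate)
Conditions: Cy2NH (1.1 equiv), DMF, 50 °C; BnBr (1.1 equiv), 50 °C, 2 h
Reagents that add atoms: benzyl bromide, BrCc1ccccc1
Why: Carboxylate O-alkylation (SN2): with one equivalent of amine only the far more acidic α-keto carboxylic acid (pKa about 2.5 against 4.7) is ionised, so the 1-ester forms selectively, as known for other 1-monoesters of 2-oxoglutaric acid; no stereocentre.

**Step 3**
Reactants: 3 benzyl (±)-2-(diethoxyphosphoryl)-12-hydroxydodecanoate; 5 1-benzyl 2-oxoglutarate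
Product: 6 (4E/Z)-4,5-bis[(benzyloxy)carbonyl]-15-hydroxypentadec-4-enoic acid
Conditions: 3 (1.15 equiv), NaH (2.15 equiv in all; 5 pre-formed as its sodium salt), THF/DMF, 0 °C → rt, 3 h; 1 M HCl; NaHCO3/HCl extraction
Reagents that add atoms: none
Why: Horner–Wadsworth–Emmons olefination: the phosphonate carbanion adds to the aldehyde-like α-keto ester carbonyl (known for α-alkylphosphonoacetates with 2-oxoglutarate diesters) while the C5 acid is masked as its sodium carboxylate; no stereocentre is formed and the E/Z ratio does not matter because the geometry is lost in step 4.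

**Step 4**
Reactants: 6 (4E/Z)-4,5-bis[(benzyloxy)carbonyl]-15-hydroxypentadec-4-enoic acid
Product: 7 benzyl (2R)-2-[(1S)-1-[(benzyloxy)carbonyl]-11-hydroxyundecyl]-5-oxooxolane-2-carboxylate
Conditions: SQ (10 mol %, whichever pseudo-enantiomer leads to the 2R,1′S lactone), toluene (0.05 M), 50 °C, 48 h; AcOH quench; NaHCO3 wash removes unreacted 6
Reagents that add atoms: none
Why: Proposed new method: catalytic enantioselective 5-exo-trig oxa-Michael hydrolactonisation of a carboxylic acid onto a tetrasubstituted 2,3-dialkylbutenedioate with catalyst-controlled protonation – the quinuclidine ionises the CO2H to a chiral ammonium carboxylate while the squaramide binds the C5 ester carbonyl (activating C4 and stabilising the developing enolate), carboxylate O adds to the Re face of C4 (forms the ring C–O bond, sets 2R), the squaramide-bound C5 enolate is protonated on its Re face by the quinuclidinium N–H (sets 1′S; alkene geometry is erased at the enolate so E and Z converge), and the neutral lactone, favoured by release of strain in the tetrasubstituted alkene and not re-ionised in the acid-buffered medium, dissociates; closest known reaction types are amine–squaramide-catalysed intramolecular oxa-Michael additions of carboxylic acids to enones (phthalides), organocatalytic Michael addition/enantioselective protonation, and the enzymatic cycloisomerisation of 3-carboxymuconate to a lactone with a carboxylated quaternary C–O centre.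

**Step 5**
Reactants: 8 (R)-malic acid
Product: 9 (3R)-2,5-dioxooxolan-3-yl trifluoroacetate ((R)-O-trifluoroacetylmalic anhydride)
Conditions: TFAA (3 equiv), neat, 0 °C → rt, 2 h; evaporate to dryness
Reagents that add atoms: trifluoroacetic anhydride, O=C(OC(=O)C(F)(F)F)C(F)(F)F
Why: Known dehydrative cyclisation/O-acylation of malic acid with TFAA to the five-membered anhydride with the hydroxyl masked as trifluoroacetate; no bond to the stereocentre is broken, so (R) is retained.

**Step 6**
Reactants: 7 benzyl (2R)-2-[(1S)-1-[(benzyloxy)carbonyl]-11-hydroxyundecyl]-5-oxooxolane-2-carboxylate; 9 (R)-O-trifluoroacetylmalic anhydride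
Product: 11 (3R)-4-{[(11S)-12-(benzyloxy)-11-{(2R)-2-[(benzyloxy)carbonyl]-5-oxooxolan-2-yl}-12-oxododecyl]oxy}-3-hydroxy-4-oxobutanoic acid, via trifluoroacetate ester 10 (not isolated)
Conditions: 9 (2.5 equiv), THF (0.5 M), rt, 16 h; then H2O/THF, rt, 1 h
Reagents that add atoms: none
Why: Alcoholysis of an unsymmetrical cyclic anhydride: the primary alcohol attacks the carbonyl made more electrophilic by the adjacent trifluoroacetoxy group (C1), the known way to malic acid 1-monoesters; the O-trifluoroacetyl group blocks over-acylation and is hydrolysed on work-up, and without base no stereocentre is touched.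

**Step 7**
Reactants: 11 (3R)-4-{[(11S)-12-(benzyloxy)-11-{(2R)-2-[(benzyloxy)carbonyl]-5-oxooxolan-2-yl}-12-oxododecyl]oxy}-3-hydroxy-4-oxobutanoic acid
Product: 12 (3R)-4-{[(11S)-11-carboxy-11-[(2R)-2-carboxy-5-oxooxolan-2-yl]undecyl]oxy}-3-hydroxy-4-oxobutanoic acid (CNP0457473.1)
Conditions: H2 (1 atm), 10% Pd/C, EtOAc, rt, 4 h
Reagents that add atoms: none
Why: Palladium-catalysed hydrogenolysis of the two benzyl esters under neutral conditions leaves the lactone, the malate ester, the free hydroxyl and all three stereocentres untouched.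

**Compound list**
1 | benzyl diethylphosphonoacetate | CCOP(=O)(OCC)CC(=O)OCc1ccccc1 | starting material
2 | 10-bromodecan-1-ol | OCCCCCCCCCCBr | starting material
3 | benzyl (±)-2-(diethoxyphosphoryl)-12-hydroxydodecanoate | CCOP(=O)(OCC)C(CCCCCCCCCCO)C(=O)OCc1ccccc1 | intermediate
4 | 2-oxoglutaric acid | OC(=O)CCC(=O)C(=O)O | starting material
5 | 5-(benzyloxy)-4,5-dioxopentanoic acid (1-benzyl 2-oxoglutarate) | OC(=O)CCC(=O)C(=O)OCc1ccccc1 | intermediate
6 | (4E/Z)-4,5-bis[(benzyloxy)carbonyl]-15-hydroxypentadec-4-enoic acid (geometry mixture) | OC(=O)CCC(C(=O)OCc1ccccc1)=C(CCCCCCCCCCO)C(=O)OCc2ccccc2 | intermediate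
7 | benzyl (2R)-2-[(1S)-1-[(benzyloxy)carbonyl]-11-hydroxyundecyl]-5-oxooxolane-2-carboxylate | OCCCCCCCCCC[C@H](C(=O)OCc1ccccc1)[C@@]2(C(=O)OCc3ccccc3)CCC(=O)O2 | intermediate
8 | (R)-malic acid | O=C(O)C[C@@H](O)C(=O)O | starting material
9 | (3R)-2,5-dioxooxolan-3-yl trifluoroacetate | O=C1C[C@@H](OC(=O)C(F)(F)F)C(=O)O1 | intermediate
10 | (3R)-4-{[(11S)-12-(benzyloxy)-11-{(2R)-2-[(benzyloxy)carbonyl]-5-oxooxolan-2-yl}-12-oxododecyl]oxy}-4-oxo-3-[(trifluoroacetyl)oxy]butanoic acid | O=C(O)C[C@@H](OC(=O)C(F)(F)F)C(=O)OCCCCCCCCCC[C@H](C(=O)OCc1ccccc1)[C@@]2(C(=O)OCc3ccccc3)CCC(=O)O2 | intermediate (not isolated)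
11 | (3R)-4-{[(11S)-12-(benzyloxy)-11-{(2R)-2-[(benzyloxy)carbonyl]-5-oxooxolan-2-yl}-12-oxododecyl]oxy}-3-hydroxy-4-oxobutanoic acid | O=C(O)C[C@@H](O)C(=O)OCCCCCCCCCC[C@H](C(=O)OCc1ccccc1)[C@@]2(C(=O)OCc3ccccc3)CCC(=O)O2 | intermediate
12 | (3R)-4-{[(11S)-11-carboxy-11-[(2R)-2-carboxy-5-oxooxolan-2-yl]undecyl]oxy}-3-hydroxy-4-oxobutanoic acid | O=C(O)C[C@@H](O)C(=O)OCCCCCCCCCC[C@H](C(=O)O)[C@@]1(C(=O)O)CCC(=O)O1 | target

**Step count:** 7 steps in total (steps 2 and 5 are one-step side branches). Longest linear sequence: 5 steps (1 → 3 → 4 → 6 → 7).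

**Three steps most likely to fail**

1. Step 4 (the proposed new step). The tetrasubstituted acceptor may be too unreactive, protonation may give the 1′-epimer, and long reaction times could erode ee through retro-oxa-Michael. The fallback uses known chemistry (ester-enolate aldol to an α-keto acid salt, acid lactonisation, chromatographic resolution); it sets out from 5 and comes back to the route at 7. Purchased 12-hydroxydodecanoic acid F1 is benzylated (BnBr, KHCO3, DMF) to benzyl 12-hydroxydodecanoate F2. Its alkoxide–enolate dianion (LDA, 2.1 equiv, THF, −78 °C) is added to the lithium carboxylate of 5 (LiHMDS, 1 equiv) and, after AcOH quench, gives 4,5-bis[(benzyloxy)carbonyl]-4,15-dihydroxypentadecanoic acid F3 as a stereoisomer mixture. TsOH (cat.) in toluene at 50 °C closes the γ-lactone to benzyl 2-{1-[(benzyloxy)carbonyl]-11-hydroxyundecyl}-5-oxooxolane-2-carboxylate F4 (all four stereoisomers). The (2R*,1′S*) pair is separated on silica and resolved by preparative chiral SFC to give 7; this delivers at most a quarter of the material.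

2. Step 3. The sodium salt of 5 may be poorly soluble or enolise, giving low conversion to the tetrasubstituted alkene. The fallback sets out from 5 and 3 and comes back at 6. Compound 5 is benzylated (BnBr, K2CO3, DMF) to dibenzyl 2-oxopentanedioate F5, which undergoes the diester Horner–Wadsworth–Emmons reaction with the sodium salt of 3 (NaH, THF) to give benzyl 4,5-bis[(benzyloxy)carbonyl]-15-hydroxypentadec-4-enoate F6. One equivalent of LiOH (THF/H2O, 0 °C) or pig-liver esterase at pH 7 then cleaves only the unhindered saturated benzyl ester and returns 6.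

3. Step 6. The alcohol may open the anhydride at the wrong carbonyl, or trifluoroacetyl transfer to the alcohol may stall conversion. The fallback reverses the polarity of the ester bond formation; it sets out from 7 and 8 and comes back at 12. Compound 7 is converted (I2, PPh3, imidazole, CH2Cl2) into benzyl (2R)-2-[(1S)-1-[(benzyloxy)carbonyl]-11-iodoundecyl]-5-oxooxolane-2-carboxylate F7. Compound 8 is converted with 2,2-dimethoxypropane/TsOH into 2-[(4R)-2,2-dimethyl-5-oxo-1,3-dioxolan-4-yl]acetic acid F8, benzylated (BnBr, Et3N) to benzyl 2-[(4R)-2,2-dimethyl-5-oxo-1,3-dioxolan-4-yl]acetate F9, and hydrolysed (AcOH/H2O, 50 °C) to (2R)-4-(benzyloxy)-2-hydroxy-4-oxobutanoic acid F10. The caesium carboxylate of F10 (Cs2CO3, 0.5 equiv, DMF, rt; no excess base, so the lactone is safe) is alkylated by F7 to give benzyl (2R)-2-[(1S)-1-[(benzyloxy)carbonyl]-11-{[(2R)-4-(benzyloxy)-2-hydroxy-4-oxobutanoyl]oxy}undecyl]-5-oxooxolane-2-carboxylate F11. Hydrogenolysis (H2, Pd/C, EtOAc) of its three benzyl esters gives 12.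

**Further compounds**
F1 | step 4 | 12-hydroxydodecanoic acid (purchased) | OCCCCCCCCCCCC(=O)O
F2 | step 4 | benzyl 12-hydroxydodecanoate | OCCCCCCCCCCCC(=O)OCc1ccccc1
F3 | step 4 | 4,5-bis[(benzyloxy)carbonyl]-4,15-dihydroxypentadecanoic acid (stereoisomer mixture) | OC(=O)CCC(O)(C(=O)OCc1ccccc1)C(CCCCCCCCCCO)C(=O)OCc2ccccc2
F4 | step 4 | benzyl 2-{1-[(benzyloxy)carbonyl]-11-hydroxyundecyl}-5-oxooxolane-2-carboxylate (all four stereoisomers) | OCCCCCCCCCCC(C(=O)OCc1ccccc1)C2(C(=O)OCc3ccccc3)CCC(=O)O2
F5 | step 3 | dibenzyl 2-oxopentanedioate | O=C(CCC(=O)C(=O)OCc1ccccc1)OCc2ccccc2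
F6 | step 3 | benzyl 4,5-bis[(benzyloxy)carbonyl]-15-hydroxypentadec-4-enoate (E/Z mixture) | O=C(CCC(C(=O)OCc1ccccc1)=C(CCCCCCCCCCO)C(=O)OCc2ccccc2)OCc3ccccc3
F7 | step 6 | benzyl (2R)-2-[(1S)-1-[(benzyloxy)carbonyl]-11-iodoundecyl]-5-oxooxolane-2-carboxylate | ICCCCCCCCCC[C@H](C(=O)OCc1ccccc1)[C@@]2(C(=O)OCc3ccccc3)CCC(=O)O2
F8 | step 6 | 2-[(4R)-2,2-dimethyl-5-oxo-1,3-dioxolan-4-yl]acetic acid | CC1(C)O[C@H](CC(=O)O)C(=O)O1
F9 | step 6 | benzyl 2-[(4R)-2,2-dimethyl-5-oxo-1,3-dioxolan-4-yl]acetate | CC1(C)O[C@H](CC(=O)OCc2ccccc2)C(=O)O1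
F10 | step 6 | (2R)-4-(benzyloxy)-2-hydroxy-4-oxobutanoic acid | O=C(OCc1ccccc1)C[C@@H](O)C(=O)O
F11 | step 6 | benzyl (2R)-2-[(1S)-1-[(benzyloxy)carbonyl]-11-{[(2R)-4-(benzyloxy)-2-hydroxy-4-oxobutanoyl]oxy}undecyl]-5-oxooxolane-2-carboxylate | O=C(OCc1ccccc1)C[C@@H](O)C(=O)OCCCCCCCCCC[C@H](C(=O)OCc2ccccc2)[C@@]3(C(=O)OCc4ccccc4)CCC(=O)O3
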